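## Retrosynthetic overview

1. The target comes from a bis-silyl ether by desilylation. That ether comes from a C5 aryl triflate by Suzuki–Miyaura coupling, and the triflate from a 2,3-dihydrobenzofuran-5-ol. The C5–C bond therefore replaces a C5–O bond.
2. The 5-ol comes from its 4-methoxycarbonyl derivative by dealkylation and protodecarboxylation. The ester is a temporary group that activates the quinone, directs the site of attack and binds the metal.
3. The 4-ester comes from a biomimetic, enantioselective formal (3+2) cycloaddition of 2-methoxycarbonyl-1,4-benzoquinone with (E)-3,4,5-trimethoxycinnamyl TBS ether. C3–C3a forms first, then O1–C2 closes the dihydrofuran (ring B), the only ring closed. Ring A arises from the quinone by aromatisation, and ring C is bought.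
4. Enabling feature: on ring A, O1 (at C7a) and C5 are para, so ring A is a masked 1,4-benzoquinone. C2 is benzylic to ring C, whose para methoxy group carries the charge as an O-methyl quinone methide. The trans C2/C3 pair is the imprint of an (E)-C7=C8 cinnamyl bond.

Key step: step 4

Assumption: the (S,S) ligand is taken to give the (2R,3S) series; both ligand enantiomers are commercial, and the (R,R) ligand would be used if the sense of induction proves opposite.

## Route

Step 1
Reactants: 1 methyl (E)-3-(3,4,5-trimethoxyphenyl)acrylate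
Product: 2 (E)-3-(3,4,5-trimethoxyphenyl)prop-2-en-1-ol
Conditions: iBu2AlH (DIBAL-H, 2.5 equiv), CH2Cl2, −78 °C to 0 °C
Reagents that add atoms: none
Why: Hydride reduction of an α,β-unsaturated ester with iBu2AlH proceeds 1,2 at low temperature and should leave the E alkene untouched.

Step 2
Reactants: 2 (E)-3-(3,4,5-trimethoxyphenyl)prop-2-en-1-ol
Product: 3 (E)-tert-butyldimethyl{[3-(3,4,5-trimethoxyphenyl)prop-2-en-1-yl]oxy}silane
Conditions: TBSCl, imidazole, DMF, rt
Reagents that add atoms: tert-butyldimethylsilyl chloride, CC(C)(C)[Si](C)(C)Cl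
Why: Standard O-silylation masks the alcohol so that it cannot add to the quinone, and a silyl ether is a poor leaving group toward a mild Lewis acid.

Step 3
Reactants: 4 methyl 2,5-dihydroxybenzoate
Product: 5 methyl 3,6-dioxocyclohexa-1,4-diene-1-carboxylate (2-methoxycarbonyl-1,4-benzoquinone)
Conditions: Ag2O, MgSO4, CH2Cl2, rt, dark; filtered and used at once
Reagents that add atoms: none
Why: Two-electron hydroquinone-to-quinone oxidation under neutral anhydrous conditions suits this electron-poor, moisture-sensitive quinone.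

Step 4
Reactants: 3 (E)-tert-butyldimethyl{[3-(3,4,5-trimethoxyphenyl)prop-2-en-1-yl]oxy}silane; 5 methyl 3,6-dioxocyclohexa-1,4-diene-1-carboxylate
Product: 7 methyl (2R,3S)-3-{[(tert-butyldimethylsilyl)oxy]methyl}-5-hydroxy-2-(3,4,5-trimethoxyphenyl)-2,3-dihydro-1-benzofuran-4-carboxylate, via benzylic cation zwitterion 6 (not isolated)
Conditions: Cu(OTf)2 (10 mol %), (S,S)-tBu-BOX [2,2'-(propane-2,2-diyl)bis((4S)-4-tert-butyl-4,5-dihydro-1,3-oxazole)] (11 mol %), 4 Å molecular sieves, CH2Cl2, −40 °C to −20 °C
Reagents that add atoms: none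
Why: Divalent copper binds 5 through the ester C=O and the neighbouring quinone C=O, so the ring CH next to the ester becomes a doubly activated acceptor; the CH2OTBS-bearing alkene carbon of 3 attacks it (C3–C3a) and enolisation gives zwitterion 6, whose C2 cation is an O-methylated para-quinone methide of ring C, to which the oxygen of the second quinone carbonyl, now a phenolate ortho to the new bond, adds (O1–C2), the same bond order as in the presumed biosynthesis of 8–5' neolignans (C8–C5' coupling, then phenol addition to the quinone methide). The closest known reaction type is the chiral Lewis acid catalysed formal (3+2) cycloaddition of 2-alkoxycarbonyl- and 2-alkoxy-1,4-benzoquinones with styrenes, propenylbenzenes and 2H-chromenes to give 2-aryl-2,3-dihydrobenzofuran-5-ols. The only ring closed is the dihydrofuran, in a 5-exo-trig mode with respect to the exocyclic C2=C(aryl) bond of the quinoid cation, while ring A arises by aromatisation of the quinone. C3 is set in the C–C bond formation, where the tert-butyl groups of the ligand leave one face of the planar chelate open and the electron-rich ring C stacks over the quinone, so that the Re face of the alkene carbon should be bonded; C2 is set in the ring closure by C3, because the aryl group takes the side opposite to CH2OTBS, which is also what the E geometry delivers in a suprafacial addition and what equilibration through 6 would favour. The step needs site selectivity on the quinone (the ester activates only the adjacent CH), regioselectivity on the alkene (only C2 can be stabilised by ring C) and O- over C-closure (a cyclobutane from C-closure can reopen to 6 on warming, the aromatic product cannot).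

Step 5
Reactants: 7 methyl (2R,3S)-3-{[(tert-butyldimethylsilyl)oxy]methyl}-5-hydroxy-2-(3,4,5-trimethoxyphenyl)-2,3-dihydro-1-benzofuran-4-carboxylate
Product: 8 (2R,3S)-3-{[(tert-butyldimethylsilyl)oxy]methyl}-5-hydroxy-2-(3,4,5-trimethoxyphenyl)-2,3-dihydro-1-benzofuran-4-carboxylic acid
Conditions: LiI (5 equiv), pyridine, reflux; then cold 0.5 M HCl
Reagents that add atoms: none
Why: Nucleophilic ester cleavage (SN2 of iodide at the ester methyl carbon) is insensitive to the two ortho substituents that block attack at the acyl carbon, and it should spare the aryl methyl ethers, the silyl ether and both stereocentres.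

Step 6
Reactants: 8 (2R,3S)-3-{[(tert-butyldimethylsilyl)oxy]methyl}-5-hydroxy-2-(3,4,5-trimethoxyphenyl)-2,3-dihydro-1-benzofuran-4-carboxylic acid
Product: 9 (2R,3S)-3-{[(tert-butyldimethylsilyl)oxy]methyl}-2-(3,4,5-trimethoxyphenyl)-2,3-dihydro-1-benzofuran-5-ol
Conditions: Ag2CO3 (10 mol %), AcOH (5 mol %), DMSO, 120 °C
Reagents that add atoms: none
Why: In this silver-catalysed protodecarboxylation of an ortho-substituted benzoic acid, the two ortho groups twist the carboxylate out of plane and the ortho oxygen stabilises the aryl-silver species before protonation, and no stereocentre takes part.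

Step 7
Reactants: 9 (2R,3S)-3-{[(tert-butyldimethylsilyl)oxy]methyl}-2-(3,4,5-trimethoxyphenyl)-2,3-dihydro-1-benzofuran-5-ol
Product: 10 (2R,3S)-3-{[(tert-butyldimethylsilyl)oxy]methyl}-2-(3,4,5-trimethoxyphenyl)-2,3-dihydro-1-benzofuran-5-yl trifluoromethanesulfonate
Conditions: Tf2O, pyridine, CH2Cl2, 0 °C
Reagents that add atoms: trifluoromethanesulfonic anhydride, O=S(=O)(OS(=O)(=O)C(F)(F)F)C(F)(F)F
Why: O-Sulfonylation of the only free hydroxyl group turns the C5–O bond into a cross-coupling handle.

Step 8
Reactants: 10 (2R,3S)-3-{[(tert-butyldimethylsilyl)oxy]methyl}-2-(3,4,5-trimethoxyphenyl)-2,3-dihydro-1-benzofuran-5-yl trifluoromethanesulfonate; 11 (E)-tert-butyldimethyl{[3-(4,4,5,5-tetramethyl-1,3,2-dioxaborolan-2-yl)prop-2-en-1-yl]oxy}silane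
Product: 12 (2R,3S)-5-[(E)-3-{(tert-butyldimethylsilyl)oxy}prop-1-en-1-yl]-3-{[(tert-butyldimethylsilyl)oxy]methyl}-2-(3,4,5-trimethoxyphenyl)-2,3-dihydro-1-benzofuran
Conditions: PdCl2(dppf) (5 mol %), K3PO4, 1,4-dioxane/H2O, 80 °C
Reagents that add atoms: none
Why: Suzuki–Miyaura coupling of an aryl triflate with an alkenyl boronate proceeds with retention of the E geometry and tolerates silyl ethers and the benzylic ether.

Step 9
Reactants: 12 (2R,3S)-5-[(E)-3-{(tert-butyldimethylsilyl)oxy}prop-1-en-1-yl]-3-{[(tert-butyldimethylsilyl)oxy]methyl}-2-(3,4,5-trimethoxyphenyl)-2,3-dihydro-1-benzofuran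
Product: 13 (E)-3-[(2R,3S)-3-(hydroxymethyl)-2-(3,4,5-trimethoxyphenyl)-2,3-dihydro-1-benzofuran-5-yl]prop-2-en-1-ol (target)
Conditions: Bu4NF (2.5 equiv), THF, 0 °C to rt
Reagents that add atoms: none
Why: Fluoride-driven desilylation frees both primary alcohols under conditions that touch neither the alkene nor the stereocentres.

## Compound list

1 | methyl (E)-3-(3,4,5-trimethoxyphenyl)acrylate | COC(=O)/C=C/c1cc(OC)c(OC)c(OC)c1 | starting material
2 | (E)-3-(3,4,5-trimethoxyphenyl)prop-2-en-1-ol | OC/C=C/c1cc(OC)c(OC)c(OC)c1 | intermediate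
3 | (E)-tert-butyldimethyl{[3-(3,4,5-trimethoxyphenyl)prop-2-en-1-yl]oxy}silane | CC(C)(C)[Si](C)(C)OC/C=C/c1cc(OC)c(OC)c(OC)c1 | intermediate
4 | methyl 2,5-dihydroxybenzoate | COC(=O)c1cc(O)ccc1O | starting material
5 | methyl 3,6-dioxocyclohexa-1,4-diene-1-carboxylate | COC(=O)C1=CC(=O)C=CC1=O | intermediate
6 | benzylic cation zwitterion (open-chain adduct after enolisation; C3 configured as in 7, C2 cationic, phenolate at C7a) | COc1cc([CH+][C@H](CO[Si](C)(C)C(C)(C)C)c2c([O-])ccc(O)c2C(=O)OC)cc(OC)c1OC | intermediate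
7 | methyl (2R,3S)-3-{[(tert-butyldimethylsilyl)oxy]methyl}-5-hydroxy-2-(3,4,5-trimethoxyphenyl)-2,3-dihydro-1-benzofuran-4-carboxylate | COc1cc([C@@H]2Oc3ccc(O)c(C(=O)OC)c3[C@H]2CO[Si](C)(C)C(C)(C)C)cc(OC)c1OC | intermediate
8 | (2R,3S)-3-{[(tert-butyldimethylsilyl)oxy]methyl}-5-hydroxy-2-(3,4,5-trimethoxyphenyl)-2,3-dihydro-1-benzofuran-4-carboxylic acid | COc1cc([C@@H]2Oc3ccc(O)c(C(=O)O)c3[C@H]2CO[Si](C)(C)C(C)(C)C)cc(OC)c1OC | intermediate
9 | (2R,3S)-3-{[(tert-butyldimethylsilyl)oxy]methyl}-2-(3,4,5-trimethoxyphenyl)-2,3-dihydro-1-benzofuran-5-ol | COc1cc([C@@H]2Oc3ccc(O)cc3[C@H]2CO[Si](C)(C)C(C)(C)C)cc(OC)c1OC | intermediate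
10 | (2R,3S)-3-{[(tert-butyldimethylsilyl)oxy]methyl}-2-(3,4,5-trimethoxyphenyl)-2,3-dihydro-1-benzofuran-5-yl trifluoromethanesulfonate | COc1cc([C@@H]2Oc3ccc(OS(=O)(=O)C(F)(F)F)cc3[C@H]2CO[Si](C)(C)C(C)(C)C)cc(OC)c1OC | intermediate
11 | (E)-tert-butyldimethyl{[3-(4,4,5,5-tetramethyl-1,3,2-dioxaborolan-2-yl)prop-2-en-1-yl]oxy}silane | CC(C)(C)[Si](C)(C)OC/C=C/B1OC(C)(C)C(C)(C)O1 | starting material
12 | (2R,3S)-5-[(E)-3-{(tert-butyldimethylsilyl)oxy}prop-1-en-1-yl]-3-{[(tert-butyldimethylsilyl)oxy]methyl}-2-(3,4,5-trimethoxyphenyl)-2,3-dihydro-1-benzofuran | COc1cc([C@@H]2Oc3ccc(/C=C/CO[Si](C)(C)C(C)(C)C)cc3[C@H]2CO[Si](C)(C)C(C)(C)C)cc(OC)c1OC | intermediate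
13 | (E)-3-[(2R,3S)-3-(hydroxymethyl)-2-(3,4,5-trimethoxyphenyl)-2,3-dihydro-1-benzofuran-5-yl]prop-2-en-1-ol | COc1cc([C@@H]2Oc3ccc(/C=C/CO)cc3[C@H]2CO)cc(OC)c1OC | target

## Step count and risks

Total step count: 9.
Longest linear sequence: 8 steps (steps 1, 2, 4, 5, 6, 7, 8, 9).

Steps most likely to fail:

**Step 4.**
- What may go wrong: poor facial selectivity at the alkene, caused by competition from an unligated or exo pathway, or slow addition that lets the background reaction take over.
- Fallback: it sets out from 3 and 5, comes back at 8, and replaces catalyst control by a classical resolution that uses the temporary carboxyl group as its handle.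
- The cycloaddition is run with Cu(OTf)2 alone. It should give the trans adduct as the racemate, that is 7 together with methyl (2S,3R)-3-{[(tert-butyldimethylsilyl)oxy]methyl}-5-hydroxy-2-(3,4,5-trimethoxyphenyl)-2,3-dihydro-1-benzofuran-4-carboxylate F1.
- LiI in refluxing pyridine then gives the racemic acid, 8 together with the (2S,3R)-configured carboxylic acid F2.
- Crystallisation with enantiopure 1-phenylethylamine should deposit the less soluble diastereomeric salt, the 1-phenylethylammonium salt of 8 F3. The amine enantiomer is chosen so that it is the salt of 8 that crystallises.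
- Acidification returns 8.

**Step 6.**
- What may go wrong: slow loss of CO2, oxidation of the electron-rich phenol by silver, or desilylation followed by lactonisation onto the acid.
- Fallback: it sets out from 7, comes back at 9, bypasses 8, and removes the extra carbon as CO instead of CO2.
- iBu2AlH reduces the ester to (2R,3S)-3-{[(tert-butyldimethylsilyl)oxy]methyl}-4-(hydroxymethyl)-2-(3,4,5-trimethoxyphenyl)-2,3-dihydro-1-benzofuran-5-ol F4.
- MnO2 in CH2Cl2 oxidises the benzylic alcohol to (2R,3S)-3-{[(tert-butyldimethylsilyl)oxy]methyl}-5-hydroxy-2-(3,4,5-trimethoxyphenyl)-2,3-dihydro-1-benzofuran-4-carbaldehyde F5.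
- Stoichiometric RhCl(PPh3)3 in refluxing toluene (Tsuji–Wilkinson decarbonylation) should then give 9.

**Step 5.**
- What may go wrong: incomplete dealkylation of the hindered, hydrogen-bonded ester, or competing cleavage of aryl methyl ethers on prolonged heating.
- Fallback: it sets out from 4, comes back at 8, and changes the ester to one that is removed by metal catalysis at room temperature.
- Ti(OiPr)4-catalysed transesterification in allyl alcohol gives allyl 2,5-dihydroxybenzoate F6.
- Ag2O oxidises it to allyl 3,6-dioxocyclohexa-1,4-diene-1-carboxylate F7.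
- The copper-catalysed cycloaddition with 3 under the conditions of step 4 gives allyl (2R,3S)-3-{[(tert-butyldimethylsilyl)oxy]methyl}-5-hydroxy-2-(3,4,5-trimethoxyphenyl)-2,3-dihydro-1-benzofuran-4-carboxylate F8.
- Pd(PPh3)4 with morpholine in THF transfers the allyl group to the amine through a π-allyl complex of divalent palladium and frees 8.

## Further compounds

F1 | step 4 | methyl (2S,3R)-3-{[(tert-butyldimethylsilyl)oxy]methyl}-5-hydroxy-2-(3,4,5-trimethoxyphenyl)-2,3-dihydro-1-benzofuran-4-carboxylate (enantiomer of 7, second component of the racemate) | COc1cc([C@H]2Oc3ccc(O)c(C(=O)OC)c3[C@@H]2CO[Si](C)(C)C(C)(C)C)cc(OC)c1OC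
F2 | step 4 | (2S,3R)-3-{[(tert-butyldimethylsilyl)oxy]methyl}-5-hydroxy-2-(3,4,5-trimethoxyphenyl)-2,3-dihydro-1-benzofuran-4-carboxylic acid (enantiomer of 8, second component of the racemate) | COc1cc([C@H]2Oc3ccc(O)c(C(=O)O)c3[C@@H]2CO[Si](C)(C)C(C)(C)C)cc(OC)c1OC
F3 | step 4 | 1-phenylethylammonium salt of 8 (one amine enantiomer, drawn without its configuration) | COc1cc([C@@H]2Oc3ccc(O)c(C(=O)[O-])c3[C@H]2CO[Si](C)(C)C(C)(C)C)cc(OC)c1OC.CC([NH3+])c1ccccc1
F4 | step 6 | (2R,3S)-3-{[(tert-butyldimethylsilyl)oxy]methyl}-4-(hydroxymethyl)-2-(3,4,5-trimethoxyphenyl)-2,3-dihydro-1-benzofuran-5-ol | COc1cc([C@@H]2Oc3ccc(O)c(CO)c3[C@H]2CO[Si](C)(C)C(C)(C)C)cc(OC)c1OC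
F5 | step 6 | (2R,3S)-3-{[(tert-butyldimethylsilyl)oxy]methyl}-5-hydroxy-2-(3,4,5-trimethoxyphenyl)-2,3-dihydro-1-benzofuran-4-carbaldehyde | COc1cc([C@@H]2Oc3ccc(O)c(C=O)c3[C@H]2CO[Si](C)(C)C(C)(C)C)cc(OC)c1OC
F6 | step 5 | allyl 2,5-dihydroxybenzoate | C=CCOC(=O)c1cc(O)ccc1O
F7 | step 5 | allyl 3,6-dioxocyclohexa-1,4-diene-1-carboxylate | C=CCOC(=O)C1=CC(=O)C=CC1=O
F8 | step 5 | allyl (2R,3S)-3-{[(tert-butyldimethylsilyl)oxy]methyl}-5-hydroxy-2-(3,4,5-trimethoxyphenyl)-2,3-dihydro-1-benzofuran-4-carboxylate | COc1cc([C@@H]2Oc3ccc(O)c(C(=O)OCC=C)c3[C@H]2CO[Si](C)(C)C(C)(C)C)cc(OC)c1OC
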